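## The problem

Target 18 is an isoflavone: a benzo ring A fused to a 4-pyranone ring C (chromen-4-one), with the 3,4,5-trimethoxyphenyl ring B on C3. It has no stereocentre, so nothing has to be controlled in space, and any stereocentre that appears on the way can be carried as a racemate and erased. The real problem is regiochemistry and differentiation: ring A carries oxygen at C6, C7 and C8a, and of the five aryl–oxygen bonds that end in a substituent only the one at C7 is a free phenol; the other four are methyl ethers. A late selective demethylation is not an option, because Lewis acids attack the central methoxy group of ring B at least as readily as a methoxy group at C7. The C7 oxygen therefore has to enter the synthesis already marked. Ring C is an enol ether conjugated to a ketone and is opened by hydroxide and other nucleophiles at C2, so it should be closed late and the last unmasking should be acidic. The electron-rich ring A intermediates (a para-methoxyphenol, an ortho-hydroxybenzylic carbinol) are prone to oxidation to quinones and to ionisation to ortho-quinone methides, which limits the oxidants and acids usable before the C4 carbonyl is in place. The feature that opens the route is the pattern of ring A itself: the C6 methoxy group and the C8a oxygen are para, the C7 oxygen sits next to C6, and C5 and C8 are unsubstituted. This is the pattern of a 4-methoxyphenol assembled from a methoxycarbene carbon (C6), a carbonyl ligand (C8a), an alpha-alkoxyvinyl group (C7, C8) and a terminal alkyne (C5, C4a).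

## Retrosynthesis

**18 from 17.** The only bond cut is the O–C bond of a tert-butyl ether on the C7 oxygen. tert-Butyl is chosen over benzyl or silyl because it must survive an organolithium, a thermal organometallic step, fluoride, MnO2 and an amide acetal, and then leave under trifluoroacetic acid without touching the methyl ethers or ring C. A benzyl vinyl ether could not be alpha-lithiated cleanly, which rules benzyl out at the very start of the sequence.

**17 from 15.** Cutting O1–C2 and C2–C3 removes C2 as a one-carbon electrophile and leaves the 2-hydroxydeoxybenzoin 15. The forward reaction passes through enaminone 16. The neighbouring cut at C3–C1' (cross-coupling of a 3-halochromone) would need ring C built and halogenated first and would bring ring B in last. The chosen cut lets ring B travel inside the alkyne fragment from the beginning and asks of the forward step only a condensation at an activated methylene group.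

**15 from 14 from 13.** These are adjustments of oxidation level and protection at the future C4: ketone 15 from carbinol 14, and 14 from silyl ether 13. The carbonyl is deliberately not carried through the ring-forming step, because an ynone is an electron-poor, base-sensitive alkyne and a poor partner for a carbene benzannulation. Propargylic silyl ethers are among the best-behaved terminal alkynes in that reaction. The price is two routine steps.

**13 from 5 and 11 (key disconnection).** Three bonds of ring A are cut: C5–C6, C4a–C8a and C8–C8a. Ring A then falls into a three-carbon piece (C6, C7, C8 in carbene complex 5), one carbonyl ligand (C8a) and a two-carbon piece (C4a, C5 in alkyne 11). Starting instead from a trioxygenated benzene would make the placement of the acyl group depend on electrophilic substitution and would still need the C7 oxygen differentiated. Here the C6 methyl ether, the C7 tert-butyl ether and the free C8a hydroxyl each arrive with their own identity. The forward reaction must insert the alkyne in one orientation only, which a terminal alkyne with a branched propargylic carbon ensures.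

**5 from 1 and 2.** The C6–C7 bond is cut between the vinyl carbon and the carbene carbon. The forward sequence is alpha-lithiation of tert-butyl vinyl ether 1 to 3, addition to Cr(CO)6 (2) to give acylate 4, and O-methylation. The whole ring A precursor comes from two commodity chemicals in one flask.

**11 from 10, 10 from 8 and 9, 8 from 7 from 6.** The silyl ether 11 comes from propargylic alcohol 10. Alcohol 10 is cut at the bond between the carbinol carbon (future C4) and the alkyne (future C4a) into arylacetaldehyde 8 and ethynylmagnesium bromide 9. Aldehyde 8 is the one-carbon homologue of 3,4,5-trimethoxybenzaldehyde 6 through enol ether 7. The alternative of adding a benzyl metal to a propynal would require an electron-rich benzylic organometallic prone to homocoupling, whereas the acetylide addition is routine.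

## Roads not taken

**Alternative 1:** Ring C is cut at O1–C8a and C4–C4a, giving an aryne for ring A and the enol of a formylated arylacetate.
- Forward step: CsF would release 4,5-methylenedioxybenzyne from silylaryl triflate A2. The enolate oxygen of methyl 3-hydroxy-2-(3,4,5-trimethoxyphenyl)acrylate A1 adds, and the aryl anion closes onto the ester to give the 6,7-methylenedioxyisoflavone A3.
- Merits: two ring C bonds form in one mild operation, and the symmetric aryne removes any question of orientation. The skeleton is reached in fewer steps than in the chosen plan.
- Weak points: symmetry is also the flaw. A3 carries a methylenedioxy bridge where the target needs OMe at C6 and OH at C7. Opening the acetal needs Lewis acids that also threaten the central methoxy group of ring B. In the resulting catechol the C7 hydroxyl, para to the C4 carbonyl, is the more acidic and alkylates first, so methylating C6 needs a protect–methylate–deprotect detour. An unsymmetrical aryne with two different alkoxy groups would be attacked at both ends, since both oxygens are remote from the triple bond.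
- Comparison: the chosen plan is longer to the skeleton, but it differentiates the two oxygens at the moment ring A forms.

**Alternative 2:** The cut is at C3–C1' and O1–C2.
- Forward step: constant-current anodic oxidation of 2,6-dimethoxyphenol A5 in the presence of enaminone A4 (the dimethylaminomethylene derivative of 4-benzyloxy-2-hydroxy-5-methoxyacetophenone) joins the enaminone alpha-carbon to the para position of the oxidised phenol. The ring A hydroxyl then displaces dimethylamine to give 7-benzyloxy-3-(4-hydroxy-3,5-dimethoxyphenyl)-6-methoxychromen-4-one A6. Methylation of the 4'-hydroxyl and debenzylation would finish.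
- Merits: no stoichiometric metal or oxidant, a very cheap ring B source, and a convergent C–C bond formation.
- Weak points: ring A still has to be bought or built as a differentiated acetophenone. The free ring A phenol of A4 is a para-methoxyphenol that should be oxidised at a potential close to that of A5, so selectivity between the two phenols, and against the para–para dimer of A5, rests on a narrow potential window. Two further steps follow the coupling.
- Comparison: in step count this road is equal or slightly shorter, and it avoids chromium. The chosen plan offers a ring-forming step whose regiochemistry follows a firm structural rule instead of a balance of oxidation potentials.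

**Alternative 3:** The cut is at C4–C4a only.
- Forward step: 3-benzyloxy-4-methoxyphenol A7 is joined through oxygen to the formylated arylacetate, and the derived (Z)-3-aryloxy-2-arylacryloyl chloride A8 is closed with SnCl4 by Friedel–Crafts acylation para to the benzyloxy group. The product is 7-benzyloxy-6-methoxy-3-(3,4,5-trimethoxyphenyl)chromen-4-one A9; hydrogenolysis ends the route.
- Merits: every step is classical and scalable. The acylation site is well defined (para to one oxygen, ortho to the other, the alternative ortho position lying between two substituents). The C7 oxygen is differentiated from the start as a benzyl ether.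
- Weak points: only the isomer of A8 with the aryloxy group cis to the acyl chloride can close, and the addition–elimination that makes the enol ether does not control this geometry. The acyl chloride is a vinylogous carbonate derivative of reduced electrophilicity. SnCl4 may cleave the benzyl ether or a methyl ether. A7 itself needs a benzylation and a Dakin or Baeyer–Villiger sequence from isovanillin.
- Comparison: this road is probably at least as short as the chosen one and uses cheaper, less toxic reagents. The chosen plan sets against it independence from alkene geometry and from Lewis acids, and a C7 protecting group removed by brief acid treatment instead of hydrogenation over the reducible C2–C3 double bond.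

Key step: step 6

Remark: alcohol 10 and its descendants 11 to 14 are racemic (one enantiomer is drawn in the SMILES) and enol ether 7 is an E/Z mixture; both elements are erased before the achiral target.

## Route

Step 1
Reactants: 1 tert-butyl vinyl ether; 2 chromium hexacarbonyl Cr(CO)6
Product: 5 pentacarbonyl[(1-tert-butoxyvinyl)(methoxy)carbene]chromium, via 1-tert-butoxyvinyllithium 3 (not isolated), via lithium acylchromate 4 (not isolated)
Conditions: 1 (1.3 equiv), t-BuLi, THF, −78 → 0 °C; Cr(CO)6, Et2O/THF, −78 °C → rt; evaporate; Me3OBF4, CH2Cl2/H2O, 0 °C
Reagents that add atoms: trimethyloxonium tetrafluoroborate, C[O+](C)C.F[B-](F)(F)F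
Why: Fischer carbene synthesis: oxygen-directed alpha-lithiation of an alkyl vinyl ether, addition of the vinyllithium to a CO ligand of zerovalent chromium, and O-methylation of the acylate by a hard oxonium salt. The excess of 1 keeps free t-BuLi away from Cr(CO)6, and the alpha-substituted vinyl group makes 5 an analogue of the isolable isopropenyl complex.

Step 2
Reactants: 6 3,4,5-trimethoxybenzaldehyde
Product: 7 1,2,3-trimethoxy-5-(2-methoxyethenyl)benzene (E/Z mixture)
Conditions: MeOCH2PPh3Cl, KOtBu, THF, 0 °C → rt
Reagents that add atoms: (methoxymethyl)triphenylphosphonium chloride, COC[P+](c1ccccc1)(c1ccccc1)c1ccccc1.[Cl-]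
Why: Wittig methoxymethylenation of a non-enolisable aromatic aldehyde; the alkene geometry is irrelevant because both isomers hydrolyse to the same aldehyde.

Step 3
Reactants: 7 1,2,3-trimethoxy-5-(2-methoxyethenyl)benzene
Product: 8 (3,4,5-trimethoxyphenyl)acetaldehyde
Conditions: 2 M aq. HCl, THF, 45 °C; used at once
Reagents that add atoms: water, O
Why: Acid hydrolysis of an enol ether (C-protonation, hydration of the oxocarbenium ion, loss of methanol) completes the one-carbon homologation; the sensitive arylacetaldehyde is not stored.

Step 4
Reactants: 8 (3,4,5-trimethoxyphenyl)acetaldehyde; 9 ethynylmagnesium bromide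
Product: 10 1-(3,4,5-trimethoxyphenyl)but-3-yn-2-ol (racemic)
Conditions: HC≡CMgBr (0.5 M in THF, 1.5 equiv), THF, −78 → 0 °C; aq. NH4Cl
Reagents that add atoms: none
Why: Grignard 1,2-addition of an acetylide, a weakly basic nucleophile that adds at low temperature faster than it enolises the aldehyde. The new carbinol centre forms as the racemate on purpose, since it becomes the C4 carbonyl.

Step 5
Reactants: 10 1-(3,4,5-trimethoxyphenyl)but-3-yn-2-ol
Product: 11 tert-butyl(dimethyl){[1-(3,4,5-trimethoxyphenyl)but-3-yn-2-yl]oxy}silane (racemic)
Conditions: TBSCl, imidazole, DMF, rt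
Reagents that add atoms: tert-butyldimethylsilyl chloride, CC(C)(C)[Si](C)(C)Cl
Why: Standard imidazole-promoted silylation of a secondary alcohol; the silyl ether removes the acidic OH and adds bulk at the propargylic carbon, both helpful in the benzannulation.

Step 6
Reactants: 5 pentacarbonyl[(1-tert-butoxyvinyl)(methoxy)carbene]chromium; 11 tert-butyl(dimethyl){[1-(3,4,5-trimethoxyphenyl)but-3-yn-2-yl]oxy}silane
Product: 13 5-tert-butoxy-2-[1-(tert-butyldimethylsilyloxy)-2-(3,4,5-trimethoxyphenyl)ethyl]-4-methoxyphenol (racemic), via tricarbonylchromium arene complex 12 (not isolated)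
Conditions: 5 (1.3 equiv), THF (0.05 M), 50 °C, Ar; then air, CH2Cl2, rt
Reagents that add atoms: none
Why: The closest known reaction type is the Dötz benzannulation of alpha-substituted alkenyl(methoxy)carbene complexes of zerovalent chromium (isopropenyl, dihydropyranyl and glycal-derived complexes) with terminal alkynes, propargylic silyl ethers included. Thermal loss of one cis CO ligand from 5 opens a site for alkyne 11, and insertion into the Cr=C bond joins the carbene carbon to the terminal CH (C5–C6) to give an eta-3 vinylcarbene. Migration of a CO ligand onto the former internal alkyne carbon forms C4a–C8a and an eta-4 vinylketene. Ring A then closes by a 6-pi electrocyclisation of this dienylketene, the ketene carbon bonding to the vinyl CH2 terminus (C8–C8a), and the cyclohexadienone enolises to the phenol, held as the Cr(CO)3 complex 12 until air releases 13. The only selectivity needed is the orientation of the alkyne: the branched propargylic carbon avoids the carbene substituents and the CO ligands during insertion, so the unsubstituted terminus ends next to the methoxy-bearing carbon and the side chain lands ortho to the new hydroxyl. Phenol formation, not cyclopentannulation, is favoured by the combination of chromium, a methoxy donor, an alkenyl carbene and THF. No stereocentre is created: the carbinol centre of 11 is carried unchanged as the racemate and the planar chirality of 12 disappears on demetalation.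

Step 7
Reactants: 13 5-tert-butoxy-2-[1-(tert-butyldimethylsilyloxy)-2-(3,4,5-trimethoxyphenyl)ethyl]-4-methoxyphenol
Product: 14 5-tert-butoxy-2-[1-hydroxy-2-(3,4,5-trimethoxyphenyl)ethyl]-4-methoxyphenol (racemic)
Conditions: TBAF, AcOH (1:1), THF, 0 °C → rt
Reagents that add atoms: none
Why: Fluoride cleavage of the Si–O bond. The acetic acid buffer keeps the medium from becoming basic enough for the phenoxide to expel the benzylic oxygen as an ortho-quinone methide, and the tert-butyl ether is inert to fluoride.

Step 8
Reactants: 14 5-tert-butoxy-2-[1-hydroxy-2-(3,4,5-trimethoxyphenyl)ethyl]-4-methoxyphenol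
Product: 15 1-(4-tert-butoxy-2-hydroxy-5-methoxyphenyl)-2-(3,4,5-trimethoxyphenyl)ethanone
Conditions: activated MnO2 (excess), CH2Cl2, rt
Reagents that add atoms: none
Why: MnO2 oxidises benzylic alcohols selectively under neutral heterogeneous conditions, and ortho-hydroxybenzylic alcohols are standard substrates. The product ketone is protected from further oxidation by its hydrogen bond to the phenol and by the deactivation of ring A.

Step 9
Reactants: 15 1-(4-tert-butoxy-2-hydroxy-5-methoxyphenyl)-2-(3,4,5-trimethoxyphenyl)ethanone
Product: 17 7-tert-butoxy-6-methoxy-3-(3,4,5-trimethoxyphenyl)chromen-4-one, via enaminone 16 (not isolated)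
Conditions: Me2NCH(OMe)2 (3 equiv), toluene, 100 °C
Reagents that add atoms: N,N-dimethylformamide dimethyl acetal, COC(OC)N(C)C
Why: This is the standard conversion of a 2-hydroxydeoxybenzoin into an isoflavone: the amide acetal condenses with the doubly activated methylene group to give enaminone 16. The ortho hydroxyl then adds to the beta-carbon and expels dimethylamine, forming O1–C2 and closing ring C.

Step 10
Reactants: 17 7-tert-butoxy-6-methoxy-3-(3,4,5-trimethoxyphenyl)chromen-4-one
Product: 18 7-hydroxy-6-methoxy-3-(3,4,5-trimethoxyphenyl)chromen-4-one
Conditions: TFA, CH2Cl2, 0 °C → rt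
Reagents that add atoms: none
Why: Acidolysis of an aryl tert-butyl ether by loss of the tert-butyl cation as isobutene; aryl methyl ethers and the chromone are stable to trifluoroacetic acid, and ring A is deactivated toward re-alkylation by the C4 carbonyl.

## Compound list

1 | tert-butyl vinyl ether | C=COC(C)(C)C | starting material
2 | chromium hexacarbonyl Cr(CO)6 | O=C=[Cr](=C=O)(=C=O)(=C=O)(=C=O)=C=O | starting material
3 | 1-tert-butoxyvinyllithium | [Li]C(=C)OC(C)(C)C | intermediate (not isolated)
4 | lithium pentacarbonyl(2-tert-butoxyprop-2-enoyl)chromate (lithium acylchromate) | [Li+].[O-]C(=[Cr](=C=O)(=C=O)(=C=O)(=C=O)=C=O)C(=C)OC(C)(C)C | intermediate (not isolated)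
5 | pentacarbonyl[(1-tert-butoxyvinyl)(methoxy)carbene]chromium | COC(=[Cr](=C=O)(=C=O)(=C=O)(=C=O)=C=O)C(=C)OC(C)(C)C | intermediate
6 | 3,4,5-trimethoxybenzaldehyde | COc1cc(C=O)cc(OC)c1OC | starting material
7 | 1,2,3-trimethoxy-5-(2-methoxyethenyl)benzene (E/Z mixture) | COC=Cc1cc(OC)c(OC)c(OC)c1 | intermediate
8 | (3,4,5-trimethoxyphenyl)acetaldehyde | O=CCc1cc(OC)c(OC)c(OC)c1 | intermediate
9 | ethynylmagnesium bromide | C#C[Mg]Br | starting material
10 | 1-(3,4,5-trimethoxyphenyl)but-3-yn-2-ol (racemic, one enantiomer drawn) | C#C[C@@H](O)Cc1cc(OC)c(OC)c(OC)c1 | intermediate
11 | tert-butyl(dimethyl){[1-(3,4,5-trimethoxyphenyl)but-3-yn-2-yl]oxy}silane (racemic, one enantiomer drawn) | C#C[C@@H](O[Si](C)(C)C(C)(C)C)Cc1cc(OC)c(OC)c(OC)c1 | intermediate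
12 | tricarbonyl(eta-6-arene)chromium complex of phenol 13 (diastereomer mixture; the SMILES shows the arene and the Cr(CO)3 fragment side by side) | COc1cc([C@@H](O[Si](C)(C)C(C)(C)C)Cc2cc(OC)c(OC)c(OC)c2)c(O)cc1OC(C)(C)C.O=C=[Cr](=C=O)=C=O | intermediate (not isolated)
13 | 5-tert-butoxy-2-[1-(tert-butyldimethylsilyloxy)-2-(3,4,5-trimethoxyphenyl)ethyl]-4-methoxyphenol (racemic, one enantiomer drawn) | COc1cc([C@@H](O[Si](C)(C)C(C)(C)C)Cc2cc(OC)c(OC)c(OC)c2)c(O)cc1OC(C)(C)C | intermediate
14 | 5-tert-butoxy-2-[1-hydroxy-2-(3,4,5-trimethoxyphenyl)ethyl]-4-methoxyphenol (racemic, one enantiomer drawn) | COc1cc([C@@H](O)Cc2cc(OC)c(OC)c(OC)c2)c(O)cc1OC(C)(C)C | intermediate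
15 | 1-(4-tert-butoxy-2-hydroxy-5-methoxyphenyl)-2-(3,4,5-trimethoxyphenyl)ethanone | COc1cc(C(=O)Cc2cc(OC)c(OC)c(OC)c2)c(O)cc1OC(C)(C)C | intermediate
16 | 1-(4-tert-butoxy-2-hydroxy-5-methoxyphenyl)-3-(dimethylamino)-2-(3,4,5-trimethoxyphenyl)prop-2-en-1-one (enaminone, geometry not fixed) | CN(C)C=C(C(=O)c1cc(OC)c(OC(C)(C)C)cc1O)c1cc(OC)c(OC)c(OC)c1 | intermediate (not isolated)
17 | 7-tert-butoxy-6-methoxy-3-(3,4,5-trimethoxyphenyl)chromen-4-one | COc1cc2c(=O)c(-c3cc(OC)c(OC)c(OC)c3)coc2cc1OC(C)(C)C | intermediate
18 | 7-hydroxy-6-methoxy-3-(3,4,5-trimethoxyphenyl)chromen-4-one | COc1cc2c(=O)c(-c3cc(OC)c(OC)c(OC)c3)coc2cc1O | target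

## Step count and risks

Total step count: 10. Longest linear sequence: 9 steps (6 to 18 through steps 2 to 10); the carbene branch contributes one further step (step 1).

**Step 6 (key step).**
- What may go wrong: the vinylcarbene and vinylketene intermediates may be diverted into non-phenolic channels (cyclobutenone formation, incorporation of a second alkyne). The branched propargylic silyl ether may slow alkyne insertion enough for thermal decomposition of the electron-rich, beta-unsubstituted carbene complex to compete. The product may also lose its silyloxy group through an ortho-quinone methide during purification.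
- Fallback: this one gives up the benzannulation and builds the deoxybenzoin by classical acylation. It sets out from aldehyde 8. Pinnick oxidation (NaClO2, NaH2PO4, 2-methyl-2-butene) gives (3,4,5-trimethoxyphenyl)acetic acid F1. F1 acylates purchased 4-methoxybenzene-1,3-diol F2 in BF3·OEt2 at about 85 °C, at the position ortho to one hydroxyl and para to the other, to give 1-(2,4-dihydroxy-5-methoxyphenyl)-2-(3,4,5-trimethoxyphenyl)ethanone F3. Treatment of F3 with BF3·OEt2, DMF and methanesulfonyl chloride closes ring C and comes back to the route at target 18. The price is reliance on the supply of F2 and on substitution regiochemistry.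

**Step 1.**
- What may go wrong: alpha-deprotonation of the bulky vinyl ether may be incomplete. O-alkylation of the tightly ion-paired lithium acylate may be sluggish, with loss of the acid-sensitive enol ether in the aqueous oxonium medium.
- Fallback: it sets out from acylate 4. Cation exchange with tetramethylammonium bromide in water gives the isolable tetramethylammonium pentacarbonyl(2-tert-butoxyprop-2-enoyl)chromate F4. O-acylation with acetyl bromide in CH2Cl2 at −40 °C gives pentacarbonyl[(acetoxy)(1-tert-butoxyvinyl)carbene]chromium F5. Addition of methanol exchanges the acyloxy group for methoxy and returns to the route at 5. This replaces direct O-alkylation by acylation and alcoholysis under anhydrous, non-acidic conditions.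

**Step 8.**
- What may go wrong: one-electron oxidation of the para-methoxyphenol ring (phenoxy radical coupling, quinone formation) may compete with oxidation of the carbinol. Dehydration of the ortho-hydroxybenzylic alcohol through an ortho-quinone methide is also possible.
- Fallback: it sets out from 13 and masks the phenol before the oxidation. Allyl bromide and K2CO3 in DMF give the allyl ether 1-(allyloxy)-5-tert-butoxy-2-[1-(tert-butyldimethylsilyloxy)-2-(3,4,5-trimethoxyphenyl)ethyl]-4-methoxybenzene F6. TBAF gives the alcohol 1-(2-allyloxy-4-tert-butoxy-5-methoxyphenyl)-2-(3,4,5-trimethoxyphenyl)ethanol F7. Dess–Martin periodinane gives the ketone 1-(2-allyloxy-4-tert-butoxy-5-methoxyphenyl)-2-(3,4,5-trimethoxyphenyl)ethanone F8. Deallylation with Pd(PPh3)4 (zerovalent palladium) and morpholine comes back to the route at 15.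

**Step 9.**
- What may go wrong: the amide acetal may O-methylate the phenol, which blocks ring closure, or the reaction may stop at enaminone 16.
- Fallback: it sets out from 15 and changes the one-carbon source to a formate ester, so that no methylating agent is present. Claisen formylation with ethyl formate and NaH in THF gives 7-tert-butoxy-2-hydroxy-6-methoxy-3-(3,4,5-trimethoxyphenyl)chroman-4-one F9, the ring-closed tautomer of the alpha-formyl ketone. Trifluoroacetic acid in CH2Cl2 then dehydrates the hemiacetal and cleaves the tert-butyl ether in one operation, coming back to the route at 18 and bypassing 17.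

## Further compounds

F1 | step 6 | (3,4,5-trimethoxyphenyl)acetic acid | COc1cc(CC(=O)O)cc(OC)c1OC
F2 | step 6 | 4-methoxybenzene-1,3-diol (purchased) | COc1ccc(O)cc1O
F3 | step 6 | 1-(2,4-dihydroxy-5-methoxyphenyl)-2-(3,4,5-trimethoxyphenyl)ethanone | COc1cc(C(=O)Cc2cc(OC)c(OC)c(OC)c2)c(O)cc1O
F4 | step 1 | tetramethylammonium pentacarbonyl(2-tert-butoxyprop-2-enoyl)chromate | C[N+](C)(C)C.[O-]C(=[Cr](=C=O)(=C=O)(=C=O)(=C=O)=C=O)C(=C)OC(C)(C)C
F5 | step 1 | pentacarbonyl[(acetoxy)(1-tert-butoxyvinyl)carbene]chromium | CC(=O)OC(=[Cr](=C=O)(=C=O)(=C=O)(=C=O)=C=O)C(=C)OC(C)(C)C
F6 | step 8 | 1-(allyloxy)-5-tert-butoxy-2-[1-(tert-butyldimethylsilyloxy)-2-(3,4,5-trimethoxyphenyl)ethyl]-4-methoxybenzene (racemic, one enantiomer drawn) | COc1cc([C@@H](O[Si](C)(C)C(C)(C)C)Cc2cc(OC)c(OC)c(OC)c2)c(OCC=C)cc1OC(C)(C)C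
F7 | step 8 | 1-(2-allyloxy-4-tert-butoxy-5-methoxyphenyl)-2-(3,4,5-trimethoxyphenyl)ethanol (racemic, one enantiomer drawn) | COc1cc([C@@H](O)Cc2cc(OC)c(OC)c(OC)c2)c(OCC=C)cc1OC(C)(C)C
F8 | step 8 | 1-(2-allyloxy-4-tert-butoxy-5-methoxyphenyl)-2-(3,4,5-trimethoxyphenyl)ethanone | COc1cc(C(=O)Cc2cc(OC)c(OC)c(OC)c2)c(OCC=C)cc1OC(C)(C)C
F9 | step 9 | 7-tert-butoxy-2-hydroxy-6-methoxy-3-(3,4,5-trimethoxyphenyl)chroman-4-one (diastereomer mixture, racemic) | COc1cc2C(=O)C(c3cc(OC)c(OC)c(OC)c3)C(O)Oc2cc1OC(C)(C)C
A1 | alternative 1 | methyl 3-hydroxy-2-(3,4,5-trimethoxyphenyl)acrylate | COC(=O)C(=CO)c1cc(OC)c(OC)c(OC)c1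
A2 | alternative 1 | 6-(trimethylsilyl)-1,3-benzodioxol-5-yl trifluoromethanesulfonate | C[Si](C)(C)c1cc2OCOc2cc1OS(=O)(=O)C(F)(F)F
A3 | alternative 1 | 6,7-methylenedioxy-3-(3,4,5-trimethoxyphenyl)chromen-4-one | COc1cc(-c2coc3cc4OCOc4cc3c2=O)cc(OC)c1OC
A4 | alternative 2 | (E)-1-(4-benzyloxy-2-hydroxy-5-methoxyphenyl)-3-(dimethylamino)prop-2-en-1-one | CN(C)/C=C/C(=O)c1cc(OC)c(OCc2ccccc2)cc1O
A5 | alternative 2 | 2,6-dimethoxyphenol | COc1cccc(OC)c1O
A6 | alternative 2 | 7-benzyloxy-3-(4-hydroxy-3,5-dimethoxyphenyl)-6-methoxychromen-4-one | COc1cc2c(=O)c(-c3cc(OC)c(O)c(OC)c3)coc2cc1OCc1ccccc1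
A7 | alternative 3 | 3-benzyloxy-4-methoxyphenol | COc1ccc(O)cc1OCc1ccccc1
A8 | alternative 3 | (Z)-3-(3-benzyloxy-4-methoxyphenoxy)-2-(3,4,5-trimethoxyphenyl)acryloyl chloride | ClC(=O)/C(=C\Oc1ccc(OC)c(OCc2ccccc2)c1)c1cc(OC)c(OC)c(OC)c1
A9 | alternative 3 | 7-benzyloxy-6-methoxy-3-(3,4,5-trimethoxyphenyl)chromen-4-one | COc1cc2c(=O)c(-c3cc(OC)c(OC)c(OC)c3)coc2cc1OCc1ccccc1
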